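The aryl ketone is disconnected at the bond between the carbonyl carbon and ring carbon C1. C1 lies next to the phenol oxygen on C2, and C4–Br and C5–OH repeat this ortho pair across the benzene ring. That hidden twofold pattern maps onto 2,5-dibromohydroquinone. Its monoester with (S)-3-hydroxy-3,7-dimethyloct-6-enoic acid (from geraniol by Sharpless epoxidation) is the precursor. Bromine–lithium exchange at the bromide beside the acyloxy group starts an anionic Fries shift. In one operation the acyl group moves from O to C, the ketone and the C2 phenol appear, and the twin bromide stays as the bromine of the target. No protecting group is used.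

Key step: step 5

Remark on the chemistry: the ring is numbered C1 (acyl), C2 (OH), C3 (H), C4 (Br), C5 (OH), C6 (H). The carbinol centre of the target is read from the SMILES as S. Its four substituents keep the same priority order in every intermediate, so the descriptor stays S throughout.

Step 1
Reactants: 1 geraniol
Product: 2 (2S,3S)-2,3-epoxygeraniol
Conditions: Ti(OiPr)4 (5 mol%), L-(+)-diethyl tartrate (7 mol%), t-BuOOH (1.5 equiv, anhydrous in decane), 4 Å molecular sieves, CH2Cl2, −20 °C
Reagents that add atoms: tert-butyl hydroperoxide, CC(C)(C)OO
Why: Katsuki–Sharpless asymmetric epoxidation, in which the titanium tartrate complex binds the allylic alcohol so that only the 2,3-alkene is oxidised, and L-(+)-tartrate delivers oxygen to the face that sets C2 and C3 as S, C3 being the future carbinol centre.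

Step 2
Reactants: 2 (2S,3S)-2,3-epoxygeraniol
Product: 3 (S)-3,7-dimethyloct-6-ene-1,3-diol
Conditions: LiAlH4 (1.5 equiv), THF, 0 °C to rt; H2O quench
Reagents that add atoms: none
Why: Hydroxyl-directed hydride opening of a 2,3-epoxy alcohol, in which the alkoxyaluminate delivers hydride in SN2 fashion to the secondary C2 while the C3–O bond at the fully substituted carbon is untouched, so C3 keeps its S configuration and the 1,3-diol should result.

Step 3
Reactants: 3 (S)-3,7-dimethyloct-6-ene-1,3-diol
Product: 4 (S)-3-hydroxy-3,7-dimethyloct-6-enoic acid
Conditions: TEMPO (20 mol%), PhI(OAc)2 (2.2 equiv), MeCN/H2O 1:1, rt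
Reagents that add atoms: water, O
Why: Oxoammonium-mediated (TEMPO/PhI(OAc)2) oxidation, in which only the primary alcohol can react, the aldehyde hydrate is carried on to the acid in the aqueous medium, and the tertiary carbinol and the trisubstituted alkene are inert to these chlorine-free conditions.

Step 4
Reactants: 4 (S)-3-hydroxy-3,7-dimethyloct-6-enoic acid, 5 2,5-dibromohydroquinone (3 equiv)
Product: 6 2,5-dibromo-4-hydroxyphenyl (S)-3-hydroxy-3,7-dimethyloct-6-enoate
Conditions: DCC (1.05 equiv), DMAP (10 mol%), THF/CH2Cl2, 0 °C to rt; excess 5 recovered
Reagents that add atoms: none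
Why: Steglich esterification, in which the acylpyridinium ion is taken up by a phenol OH far faster than by the hindered tertiary carbinol, and the excess of the symmetric diol 5 (both OH groups equivalent) biases the statistics towards the monoester.

Step 5
Reactants: 6 2,5-dibromo-4-hydroxyphenyl (S)-3-hydroxy-3,7-dimethyloct-6-enoate
Product: 11 (S)-1-(4-bromo-2,5-dihydroxyphenyl)-3-hydroxy-3,7-dimethyloct-6-en-1-one, via dilithium salt 7 (not isolated), via aryllithium 8 (not isolated), via benzoxete adduct 9 (not isolated), via trilithium ketone salt 10 (not isolated)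
Conditions: MeLi (2.0 equiv), THF/Et2O, −78 °C; t-BuLi (2.0 equiv), −100 °C, high dilution; AcOH/THF, −100 °C to rt
Reagents that add atoms: methyllithium, [Li]C; tert-butyllithium, [Li]C(C)(C)C (they supply only the lithium of 7 to 10; no atom of either stays in 11)
Why: MeLi, a poor exchange partner, first removes only the two O–H protons (7); one equivalent of t-BuLi then exchanges the bromine flanking the acyloxy group (8) and the second destroys the t-BuBr formed, after which the aryl carbanion attacks its own ester carbonyl and the lithium hemiketal 9 opens by C–O cleavage to the o-oxidoaryl ketone 10, which is protonated cold to 11. This is the halogen–metal-exchange-initiated anionic ortho-Fries rearrangement (1,3 O-to-C acyl shift) known for o-bromophenyl and o-iodophenyl esters, a relative of the Parham cycloacylation. The only ring closed is the transient four-membered benzoxete of 9, formed by 4-exo-trig attack and opened again at once, so no ring remains in the product. No lasting stereocentre is created (the hemiketal carbon of 9 returns to sp2), the S carbinol carbon two atoms away takes no part, and quenching at −100 °C keeps the lithium aldolate 10 from retro-aldol cleavage. Site selectivity between the two bromines is needed: the one ortho to the inductively withdrawing, lithium-coordinating acyloxy group gives the better stabilised carbanion, its twin sits beside the electron-rich lithium phenoxide, and only the former carbanion is drained irreversibly by acyl transfer. Chemoselectivity over addition to the ester and over alpha-deprotonation rests on the speed of exchange with bulky t-BuLi at −100 °C and on the neighbouring alkoxide, which lowers the acidity of the CH2 group and does not yet lactonise at this temperature.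

Compound list
1 | geraniol, (E)-3,7-dimethylocta-2,6-dien-1-ol | CC(C)=CCC/C(C)=C/CO | starting material
2 | (2S,3S)-2,3-epoxygeraniol, [(2S,3S)-3-methyl-3-(4-methylpent-3-en-1-yl)oxiran-2-yl]methanol | CC(C)=CCC[C@]1(C)O[C@H]1CO | intermediate
3 | (S)-3,7-dimethyloct-6-ene-1,3-diol | CC(C)=CCC[C@](C)(O)CCO | intermediate
4 | (S)-3-hydroxy-3,7-dimethyloct-6-enoic acid | CC(C)=CCC[C@](C)(O)CC(=O)O | intermediate
5 | 2,5-dibromohydroquinone, 2,5-dibromobenzene-1,4-diol | Oc1cc(Br)c(O)cc1Br | starting material
6 | 2,5-dibromo-4-hydroxyphenyl (S)-3-hydroxy-3,7-dimethyloct-6-enoate | CC(C)=CCC[C@](C)(O)CC(=O)Oc1cc(Br)c(O)cc1Br | intermediate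
7 | dilithium salt of 6 (lithium tertiary alkoxide, lithium phenoxide) | CC(C)=CCC[C@](C)(O[Li])CC(=O)Oc1cc(Br)c(O[Li])cc1Br | intermediate
8 | aryllithium from 7, lithium in place of the bromine ortho to the acyloxy group | CC(C)=CCC[C@](C)(O[Li])CC(=O)Oc1cc(Br)c(O[Li])cc1[Li] | intermediate
9 | benzoxete adduct, four-membered lithium hemiketal from attack of the aryl carbanion on the ester carbonyl (hemiketal carbon undefined) | CC(C)=CCC[C@](C)(O[Li])CC1(O[Li])Oc2cc(Br)c(O[Li])cc21 | intermediate
10 | trilithium salt of the target ketone | CC(C)=CCC[C@](C)(O[Li])CC(=O)c1cc(O[Li])c(Br)cc1O[Li] | intermediate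
11 | (S)-1-(4-bromo-2,5-dihydroxyphenyl)-3-hydroxy-3,7-dimethyloct-6-en-1-one (CNP0227808.1) | CC(C)=CCC[C@](C)(O)CC(=O)c1cc(O)c(Br)cc1O | target

Total step count: 5
Longest linear sequence: 5 steps (1 to 11)

Steps most likely to fail

**Step 5.**
- Exchange may occur at the bromine next to the phenoxide.
- The alkyllithium may add to the aryl ester.
- A proton may pass from the alpha-CH2 to the aryl carbanion before acyl transfer.
- Each of these ends in loss of bromine or of the acyl group.

The fallback gives up the tether and joins the fragments intermolecularly. It sets out from 4 and 5 and returns at 11. Compound 5 would be converted with MOMCl and iPr2NEt into 1,4-dibromo-2,5-bis(methoxymethoxy)benzene F1. Acid 4 would be converted with MeNH(OMe)·HCl, EDC and N-methylmorpholine into the Weinreb amide (S)-3-hydroxy-N-methoxy-N,3,7-trimethyloct-6-enamide F2. The carbinol of F2 is masked with one equivalent of n-BuLi at −78 °C as the lithium alkoxide of the Weinreb amide F3. Single bromine–lithium exchange of the symmetric F1 (n-BuLi, THF, −78 °C) gives 4-bromo-2,5-bis(methoxymethoxy)phenyllithium F4. Its addition to F3 stops at the chelated tetrahedral adduct and on work-up gives (S)-1-[4-bromo-2,5-bis(methoxymethoxy)phenyl]-3-hydroxy-3,7-dimethyloct-6-en-1-one F5. Methanolysis of both phenolic acetals with dilute HCl in MeOH at rt leads to 11.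

**Step 4.**
- The symmetric diol may be acylated twice.
- The activated beta-hydroxy acid may undergo beta-elimination to the conjugated ester.

The fallback changes the acyl donor to a strained ring. It sets out from 4 and returns at 6. Carboxyl-activating lactonisation (PhSO2Cl, pyridine, 0 °C) leaves the carbinol C–O bond intact and gives (S)-4-methyl-4-(4-methylpent-3-en-1-yl)oxetan-2-one F6. Its fully substituted ring carbon leaves only acyl–oxygen cleavage open to a nucleophile. Excess 5 with Et3N and catalytic DMAP in THF should therefore open it to 6, and no external coupling reagent is present.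

**Step 3.**
- The transient beta-hydroxy aldehyde may dehydrate to the conjugated enal before it is hydrated and oxidised further.
- The oxidant may slowly attack the trisubstituted alkene.

The fallback replaces the single operation by a staged sequence with two mechanistically different oxidants. It sets out from 3 and returns at 4. Parikh–Doering oxidation (SO3·pyridine, DMSO, Et3N, 0 °C) gives (S)-3-hydroxy-3,7-dimethyloct-6-enal F7, which is used crude. Pinnick oxidation (NaClO2, NaH2PO4, 2-methylbut-2-ene, t-BuOH/H2O) then gives 4.

Further compounds
F1 | step 5 | 1,4-dibromo-2,5-bis(methoxymethoxy)benzene | COCOc1cc(Br)c(OCOC)cc1Br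
F2 | step 5 | (S)-3-hydroxy-N-methoxy-N,3,7-trimethyloct-6-enamide | CC(C)=CCC[C@](C)(O)CC(=O)N(C)OC
F3 | step 5 | lithium alkoxide of the Weinreb amide F2 | CC(C)=CCC[C@](C)(O[Li])CC(=O)N(C)OC
F4 | step 5 | 4-bromo-2,5-bis(methoxymethoxy)phenyllithium | [Li]c1cc(OCOC)c(Br)cc1OCOC
F5 | step 5 | (S)-1-[4-bromo-2,5-bis(methoxymethoxy)phenyl]-3-hydroxy-3,7-dimethyloct-6-en-1-one | CC(C)=CCC[C@](C)(O)CC(=O)c1cc(OCOC)c(Br)cc1OCOC
F6 | step 4 | (S)-4-methyl-4-(4-methylpent-3-en-1-yl)oxetan-2-one | CC(C)=CCC[C@@]1(C)CC(=O)O1
F7 | step 3 | (S)-3-hydroxy-3,7-dimethyloct-6-enal | CC(C)=CCC[C@](C)(O)CC=O
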